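**Plan**

1. Retrosynthesis: the angelate (C4–O) and anisoate (C8–O) esters are removed first, then the isopropyl group at C1 (leaving a ketone). The seven-membered ring is then cut at C8a–C8 and at C5=C6, which releases 3-methylbut-3-enal and a 4,4-disubstituted cyclopent-2-enone. That enone's quaternary carbon/carbinol pair is cut by a [2,3]-Wittig transform back to 3-methylcyclopent-2-enol.
2. Forward: the five-membered ring is present from the start; the side chain is attached by [2,3]-Wittig rearrangement; allylic oxidation gives the enone. A one-flask (4+3) annulation (α′-aldol addition, then ring-closing metathesis) closes the seven-membered ring; conjugate reduction, isopropyl addition and two acylations finish the route.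
3. Enabling feature: in the seven-membered ring, C8a lies between C1 (a former ketone) and oxygenated C8, which is an aldol pattern. The only ring alkene, C5=C6, sits next to the C4 carbinol. C8, C7, C6 and the C6 methyl can therefore be inserted as one aldehyde–alkene unit between the α′-carbon and the vinyl carbinol of a cyclopentenone.
4. Stereochemistry: a CBS reduction is the only external source of chirality. The [2,3]-Wittig step transfers it to C3a and sets C4. The aldol sets C8a (attack anti to the bulky side chain, giving the trans ring fusion) and C8 (anti aldol). Organocerium addition anti to the C8 substituent sets C1.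
5. Helpers: the cyclopentenone alkene (forces α′-enolisation, later removed by conjugate reduction), the alkynylsilane, and the silyl ether at C4–O.

Key step: step 8

Remark: bicyclic compounds are named with azulene numbering (C1 = carbinol carbon bearing isopropyl, C3a = methyl-bearing quaternary ring-fusion carbon, C4 = carbon bearing the angelate oxygen, C5=C6 = ring alkene with methyl on C6, C8 = carbon bearing the anisoate oxygen, C8a = ring-fusion CH); the [2,3]-Wittig step is assumed to follow the usual rule that the new hydroxyl ends up syn to the alkene substituent that is cis to the ether carbon.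

**Step 1**
Reactants: 1 3-methylcyclopent-2-en-1-one
Product: 2 (1S)-3-methylcyclopent-2-en-1-ol
Conditions: (R)-2-methyl-CBS-oxazaborolidine (10 mol%), BH3·SMe2, THF, −20 °C
Reagents that add atoms: none
Why: Corey–Bakshi–Shibata reduction should deliver hydride 1,2 to the enone with the alkene side acting as the large group, so the (R)-catalyst should give the (S)-allylic alcohol that carries all later absolute configuration.

**Step 2**
Reactants: 2 (1S)-3-methylcyclopent-2-en-1-ol; 3 3-bromo-1-(trimethylsilyl)prop-1-yne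
Product: 4 trimethyl(3-{[(1S)-3-methylcyclopent-2-en-1-yl]oxy}prop-1-yn-1-yl)silane
Conditions: NaH, THF, 0 → 23 °C
Reagents that add atoms: none
Why: Williamson etherification of the sodium alkoxide with the primary propargylic bromide should proceed without touching the carbinol stereocenter.

**Step 3**
Reactants: 4 trimethyl(3-{[(1S)-3-methylcyclopent-2-en-1-yl]oxy}prop-1-yn-1-yl)silane
Product: 6 (1R)-1-[(1R)-1-methylcyclopent-2-en-1-yl]prop-2-yn-1-ol, via silylated alkynol 5 (not isolated)
Conditions: n-BuLi, THF, −78 → 0 °C; then MeOH, K2CO3, 23 °C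
Reagents that add atoms: none
Why: the propargylic carbanion should undergo a suprafacial [2,3]-Wittig rearrangement that transfers the C–O configuration to the new quaternary carbon and, through the five-membered envelope transition state, places the hydroxyl syn to the ring methylene and anti to the methyl group; methanolic carbonate then removes the alkynyl silyl group.

**Step 4**
Reactants: 6 (1R)-1-[(1R)-1-methylcyclopent-2-en-1-yl]prop-2-yn-1-ol
Product: 7 tert-butyl(dimethyl){[(1R)-1-[(1R)-1-methylcyclopent-2-en-1-yl]prop-2-yn-1-yl]oxy}silane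
Conditions: TBSOTf, 2,6-lutidine, CH2Cl2, 0 °C
Reagents that add atoms: tert-butyldimethylsilyl trifluoromethanesulfonate, CC(C)(C)[Si](C)(C)OS(=O)(=O)C(F)(F)F
Why: silylation with the silyl triflate should protect the hindered secondary alcohol next to the quaternary carbon without affecting either stereocenter.

**Step 5**
Reactants: 7 tert-butyl(dimethyl){[(1R)-1-[(1R)-1-methylcyclopent-2-en-1-yl]prop-2-yn-1-yl]oxy}silane
Product: 8 (4R)-4-[(1R)-1-{[tert-butyl(dimethyl)silyl]oxy}prop-2-yn-1-yl]-4-methylcyclopent-2-en-1-one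
Conditions: CrO3, 3,5-dimethylpyrazole, CH2Cl2, −20 °C
Reagents that add atoms: chromium trioxide, O=[Cr](=O)=O
Why: allylic oxidation with the chromium trioxide–dimethylpyrazole complex should occur at the only allylic methylene (the other allylic position is quaternary) and give the cyclopent-2-enone with the quaternary carbon at C4.

**Step 6**
Reactants: 8 (4R)-4-[(1R)-1-{[tert-butyl(dimethyl)silyl]oxy}prop-2-yn-1-yl]-4-methylcyclopent-2-en-1-one
Product: 9 (4R)-4-[(1R)-1-{[tert-butyl(dimethyl)silyl]oxy}prop-2-en-1-yl]-4-methylcyclopent-2-en-1-one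
Conditions: H2 (1 atm), Pd/CaCO3 poisoned with Pb(OAc)2, quinoline, EtOAc, 23 °C
Reagents that add atoms: none
Why: semihydrogenation over the poisoned palladium catalyst should stop at the terminal alkene, the conjugated ring alkene reacting much more slowly.

**Step 7**
Reactants: 10 3-methylbut-3-en-1-ol
Product: 11 3-methylbut-3-enal
Conditions: Dess–Martin periodinane, CH2Cl2, 0 → 23 °C; filtered solution used at once
Reagents that add atoms: none
Why: Dess–Martin oxidation under non-basic conditions should give the β,γ-unsaturated aldehyde without migration of the alkene into conjugation.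

**Step 8**
Reactants: 9 (4R)-4-[(1R)-1-{[tert-butyl(dimethyl)silyl]oxy}prop-2-en-1-yl]-4-methylcyclopent-2-en-1-one; 11 3-methylbut-3-enal
Product: 13 (3aS,4R,8S,8aS)-4-{[tert-butyl(dimethyl)silyl]oxy}-8-hydroxy-3a,6-dimethyl-3a,4,7,8-tetrahydroazulen-1(8aH)-one, via aldol adduct 12 (not isolated)
Conditions: LiN(iPr)2, THF, −78 °C; 11, −78 °C; AcOH, −78 °C; then CH2Cl2 (0.005 M), second-generation Grubbs catalyst (10 mol%), 40 °C, same flask
Reagents that add atoms: none
Why: Kinetic deprotonation can only occur at the α′-methylene (the γ-carbon is quaternary), and the ring-locked E-lithium enolate should add to the aldehyde through a chair Zimmerman–Traxler transition state (directed aldol addition) to make the C8a–C8 bond; the ruthenium alkylidene then joins the vinyl group and the 1,1-disubstituted alkene of the adduct by ring-closing metathesis through metallacyclobutanes, losing ethene and making the C5=C6 bond. The closest known reaction types are aldol additions of cyclopentenone α′-enolates and ring-closing metatheses that give trisubstituted cycloheptenes. The seven-membered ring is closed in the metathesis stage, onto the chain attached by the intermolecular aldol, as an endocyclic trisubstituted alkene whose geometry is fixed by the ring. C8a is controlled by approach of the aldehyde anti to the bulky silyloxyallyl group on the neighbouring quaternary carbon, which gives the trans ring fusion, and C8 by the chair transition state of the E-enolate, which gives the anti aldol (8S). The step needs the enone alkene to stay out of the metathesis, which its conjugation and the adjacent quaternary carbon should secure, and needs addition to outrun proton transfer from the enolisable aldehyde, which the low temperature and the acid quench at −78 °C should secure.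

**Step 9**
Reactants: 13 (3aS,4R,8S,8aS)-4-{[tert-butyl(dimethyl)silyl]oxy}-8-hydroxy-3a,6-dimethyl-3a,4,7,8-tetrahydroazulen-1(8aH)-one
Product: 14 (3aS,4R,8S,8aS)-4-{[tert-butyl(dimethyl)silyl]oxy}-8-hydroxy-3a,6-dimethyl-3,3a,4,7,8,8a-hexahydroazulen-1(2H)-one
Conditions: [(Ph3P)CuH]6, toluene, 23 °C; aq NH4Cl
Reagents that add atoms: none
Why: copper hydride conjugate reduction should reduce only the enone alkene, and the copper enolate forms on the side away from C8a so that the ring-fusion stereocenter is not touched.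

**Step 10**
Reactants: 14 (3aS,4R,8S,8aS)-4-{[tert-butyl(dimethyl)silyl]oxy}-8-hydroxy-3a,6-dimethyl-3,3a,4,7,8,8a-hexahydroazulen-1(2H)-one
Product: 15 (1R,3aS,4R,8S,8aS)-4-{[tert-butyl(dimethyl)silyl]oxy}-3a,6-dimethyl-1-(propan-2-yl)-1,2,3,3a,4,7,8,8a-octahydroazulene-1,8-diol
Conditions: iPrMgCl (3 equiv), CeCl3, THF, −78 → 0 °C
Reagents that add atoms: isopropylmagnesium chloride, CC(C)[Mg]Cl
Why: the weakly basic organocerium reagent should add 1,2 to the cyclopentanone from the face opposite the C8 carbinol substituent on the adjacent C8a, which places the new tertiary hydroxyl cis to that substituent (1R).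

**Step 11**
Reactants: 15 (1R,3aS,4R,8S,8aS)-4-{[tert-butyl(dimethyl)silyl]oxy}-3a,6-dimethyl-1-(propan-2-yl)-1,2,3,3a,4,7,8,8a-octahydroazulene-1,8-diol; 16 4-methoxybenzoyl chloride
Product: 17 (1R,3aS,4R,8S,8aS)-4-{[tert-butyl(dimethyl)silyl]oxy}-1-hydroxy-3a,6-dimethyl-1-(propan-2-yl)-1,2,3,3a,4,7,8,8a-octahydroazulen-8-yl 4-methoxybenzoate
Conditions: Et3N, DMAP (cat.), CH2Cl2, 0 → 23 °C
Reagents that add atoms: none
Why: DMAP-catalysed acylation should take place only at the secondary hydroxyl, the tertiary alcohol being too hindered to react.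

**Step 12**
Reactants: 17 (1R,3aS,4R,8S,8aS)-4-{[tert-butyl(dimethyl)silyl]oxy}-1-hydroxy-3a,6-dimethyl-1-(propan-2-yl)-1,2,3,3a,4,7,8,8a-octahydroazulen-8-yl 4-methoxybenzoate
Product: 18 (1R,3aS,4R,8S,8aS)-1,4-dihydroxy-3a,6-dimethyl-1-(propan-2-yl)-1,2,3,3a,4,7,8,8a-octahydroazulen-8-yl 4-methoxybenzoate
Conditions: Bu4NF, AcOH, THF, 23 °C
Reagents that add atoms: none
Why: buffered fluoride desilylation should free the allylic hydroxyl while leaving the aryl ester and the tertiary alcohol intact.

**Step 13**
Reactants: 18 (1R,3aS,4R,8S,8aS)-1,4-dihydroxy-3a,6-dimethyl-1-(propan-2-yl)-1,2,3,3a,4,7,8,8a-octahydroazulen-8-yl 4-methoxybenzoate; 19 (2Z)-2-methylbut-2-enoic acid (angelic acid)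
Product: 20 (1R,3aS,4R,8S,8aS)-1-hydroxy-3a,6-dimethyl-4-{[(2Z)-2-methylbut-2-enoyl]oxy}-1-(propan-2-yl)-1,2,3,3a,4,7,8,8a-octahydroazulen-8-yl 4-methoxybenzoate
Conditions: 19, 2,4,6-trichlorobenzoyl chloride, Et3N, toluene, 23 °C; then 18, 80 °C
Reagents that add atoms: none
Why: Yamaguchi esterification through the mixed anhydride should acylate the hindered secondary allylic alcohol without Z-to-E isomerisation of the angelate, and the tertiary alcohol should stay free.

**Compound list**

1 | 3-methylcyclopent-2-en-1-one | CC1=CC(=O)CC1 | starting material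
2 | (1S)-3-methylcyclopent-2-en-1-ol | O[C@@H]1C=C(C)CC1 | intermediate
3 | 3-bromo-1-(trimethylsilyl)prop-1-yne | C[Si](C)(C)C#CCBr | starting material
4 | trimethyl(3-{[(1S)-3-methylcyclopent-2-en-1-yl]oxy}prop-1-yn-1-yl)silane | C[Si](C)(C)C#CCO[C@@H]1C=C(C)CC1 | intermediate
5 | (1S)-1-[(1R)-1-methylcyclopent-2-en-1-yl]-3-(trimethylsilyl)prop-2-yn-1-ol | C[Si](C)(C)C#C[C@@H](O)[C@@]1(C)C=CCC1 | intermediate
6 | (1R)-1-[(1R)-1-methylcyclopent-2-en-1-yl]prop-2-yn-1-ol | C#C[C@@H](O)[C@@]1(C)C=CCC1 | intermediate
7 | tert-butyl(dimethyl){[(1R)-1-[(1R)-1-methylcyclopent-2-en-1-yl]prop-2-yn-1-yl]oxy}silane | C#C[C@@H](O[Si](C)(C)C(C)(C)C)[C@@]1(C)C=CCC1 | intermediate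
8 | (4R)-4-[(1R)-1-{[tert-butyl(dimethyl)silyl]oxy}prop-2-yn-1-yl]-4-methylcyclopent-2-en-1-one | C#C[C@@H](O[Si](C)(C)C(C)(C)C)[C@@]1(C)C=CC(=O)C1 | intermediate
9 | (4R)-4-[(1R)-1-{[tert-butyl(dimethyl)silyl]oxy}prop-2-en-1-yl]-4-methylcyclopent-2-en-1-one | C=C[C@@H](O[Si](C)(C)C(C)(C)C)[C@@]1(C)C=CC(=O)C1 | intermediate
10 | 3-methylbut-3-en-1-ol | CC(=C)CCO | starting material
11 | 3-methylbut-3-enal | CC(=C)CC=O | intermediate
12 | (4S,5S)-4-[(1R)-1-{[tert-butyl(dimethyl)silyl]oxy}prop-2-en-1-yl]-5-[(1S)-1-hydroxy-3-methylbut-3-en-1-yl]-4-methylcyclopent-2-en-1-one | C=C[C@@H](O[Si](C)(C)C(C)(C)C)[C@@]1(C)C=CC(=O)[C@@H]1[C@@H](O)CC(C)=C | intermediate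
13 | (3aS,4R,8S,8aS)-4-{[tert-butyl(dimethyl)silyl]oxy}-8-hydroxy-3a,6-dimethyl-3a,4,7,8-tetrahydroazulen-1(8aH)-one | CC(C)(C)[Si](C)(C)O[C@@H]1C=C(C)C[C@H](O)[C@@H]2[C@]1(C)C=CC2=O | intermediate
14 | (3aS,4R,8S,8aS)-4-{[tert-butyl(dimethyl)silyl]oxy}-8-hydroxy-3a,6-dimethyl-3,3a,4,7,8,8a-hexahydroazulen-1(2H)-one | CC(C)(C)[Si](C)(C)O[C@@H]1C=C(C)C[C@H](O)[C@@H]2[C@]1(C)CCC2=O | intermediate
15 | (1R,3aS,4R,8S,8aS)-4-{[tert-butyl(dimethyl)silyl]oxy}-3a,6-dimethyl-1-(propan-2-yl)-1,2,3,3a,4,7,8,8a-octahydroazulene-1,8-diol | CC(C)(C)[Si](C)(C)O[C@@H]1C=C(C)C[C@H](O)[C@@H]2[C@]1(C)CC[C@@]2(O)C(C)C | intermediate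
16 | 4-methoxybenzoyl chloride | COc1ccc(cc1)C(Cl)=O | starting material
17 | (1R,3aS,4R,8S,8aS)-4-{[tert-butyl(dimethyl)silyl]oxy}-1-hydroxy-3a,6-dimethyl-1-(propan-2-yl)-1,2,3,3a,4,7,8,8a-octahydroazulen-8-yl 4-methoxybenzoate | CC(C)(C)[Si](C)(C)O[C@@H]1C=C(C)C[C@H](OC(=O)c2ccc(OC)cc2)[C@@H]2[C@]1(C)CC[C@@]2(O)C(C)C | intermediate
18 | (1R,3aS,4R,8S,8aS)-1,4-dihydroxy-3a,6-dimethyl-1-(propan-2-yl)-1,2,3,3a,4,7,8,8a-octahydroazulen-8-yl 4-methoxybenzoate | O[C@@H]1C=C(C)C[C@H](OC(=O)c2ccc(OC)cc2)[C@@H]2[C@]1(C)CC[C@@]2(O)C(C)C | intermediate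
19 | (2Z)-2-methylbut-2-enoic acid (angelic acid) | C/C=C(/C)C(=O)O | starting material
20 | (1R,3aS,4R,8S,8aS)-1-hydroxy-3a,6-dimethyl-4-{[(2Z)-2-methylbut-2-enoyl]oxy}-1-(propan-2-yl)-1,2,3,3a,4,7,8,8a-octahydroazulen-8-yl 4-methoxybenzoate | C/C=C(/C)C(=O)O[C@@H]1C=C(C)C[C@H](OC(=O)c2ccc(OC)cc2)[C@@H]2[C@]1(C)CC[C@@]2(O)C(C)C | target

Total step count: 13. Longest linear sequence: 12 steps (steps 1–6 and 8–13).

**Steps most likely to fail**

Step 8. Proton transfer from the enolisable β,γ-unsaturated aldehyde to the enolate, isomerisation of that aldehyde into conjugation, insufficient anti or facial selectivity in the aldol, or ring-rearrangement metathesis through the enone alkene may each erode the annulation. The fallback separates the two bond formations and removes the enone alkene before metathesis. It sets out from 9 and 11: 9 is enolised with (c-C6H11)2BCl and Et3N in Et2O at −78 °C and combined with 11 in a boron aldol reaction, and after oxidative work-up the adduct 12 is isolated. The enone alkene of 12 is then reduced with [(Ph3P)CuH]6 in toluene to (2S,3S)-3-[(1R)-1-{[tert-butyl(dimethyl)silyl]oxy}prop-2-en-1-yl]-2-[(1S)-1-hydroxy-3-methylbut-3-en-1-yl]-3-methylcyclopentan-1-one F1. Ring-closing metathesis of F1 with second-generation Grubbs catalyst in CH2Cl2 at 40 °C should give 14 directly, where the route resumes.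

Step 3. The envelope transition state may not discriminate well enough when the alkene terminus is trisubstituted, so that control at the carbinol carbon is poor. The fallback replaces sigmatropic control of that center by reagent control. It sets out from 4: the rearrangement is run without the methanolysis and 5 is isolated as a mixture of carbinol epimers. The mixture is oxidised with MnO2 in CH2Cl2 to 1-[(1R)-1-methylcyclopent-2-en-1-yl]-3-(trimethylsilyl)prop-2-yn-1-one F2. Asymmetric transfer hydrogenation of F2 with RuCl[(S,S)-TsDPEN](p-cymene) in iPrOH should return 5 as one epimer, and K2CO3 in MeOH then gives 6, where the route resumes.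

Step 10. Enolisation of the hindered ketone, β-hydride reduction by the branched Grignard reagent, retro-aldol opening of the intermediate alkoxide, or insufficient facial selectivity may intervene. The fallback brings in the three carbons as an sp2 nucleophile that has no β-hydrogen. It sets out from 14: addition of CH2=C(CH3)MgBr with CeCl3 in THF at −78 °C should give (1S,3aS,4R,8S,8aS)-4-{[tert-butyl(dimethyl)silyl]oxy}-3a,6-dimethyl-1-(prop-1-en-2-yl)-1,2,3,3a,4,7,8,8a-octahydroazulene-1,8-diol F3. Hydrogenation of the 1,1-disubstituted alkene of F3 with H2 and RhCl(PPh3)3 in benzene, which should leave the trisubstituted ring alkene untouched, gives 15, where the route resumes.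

**Further compounds**
F1 | step 8 | (2S,3S)-3-[(1R)-1-{[tert-butyl(dimethyl)silyl]oxy}prop-2-en-1-yl]-2-[(1S)-1-hydroxy-3-methylbut-3-en-1-yl]-3-methylcyclopentan-1-one | C=C[C@@H](O[Si](C)(C)C(C)(C)C)[C@@]1(C)CCC(=O)[C@@H]1[C@@H](O)CC(C)=C
F2 | step 3 | 1-[(1R)-1-methylcyclopent-2-en-1-yl]-3-(trimethylsilyl)prop-2-yn-1-one | C[Si](C)(C)C#CC(=O)[C@@]1(C)C=CCC1
F3 | step 10 | (1S,3aS,4R,8S,8aS)-4-{[tert-butyl(dimethyl)silyl]oxy}-3a,6-dimethyl-1-(prop-1-en-2-yl)-1,2,3,3a,4,7,8,8a-octahydroazulene-1,8-diol | CC(C)(C)[Si](C)(C)O[C@@H]1C=C(C)C[C@H](O)[C@@H]2[C@]1(C)CC[C@@]2(O)C(C)=C
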